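The oxolane ring (O1, C2 aryl, C3 CH2OH, C4 aroyl, C5 H2) is cut at O1–C5 and C2–C3. O1 and C2 come from 3,4-dimethoxybenzaldehyde; C3–C4–C5 with both side chains come from one reagent, an (E)-2-aroyl-allylboronate made in a single step by palladium-catalysed acylboration of a silyloxymethyl allene. The key step exploits the β-alkoxy ketone O1–C5–C4–C(=O)Ar hidden in the ring: a chiral-acid-catalysed allylboration forms C2–C3 with allylic transposition, sets C2 and C3 (2,3-cis) and unveils an aryl vinyl ketone, onto whose terminus C5 the new alkoxide O1 closes in the same flask, C4 settling trans. Desilylation gives the target.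

Key step: step 3

Remark: buta-2,3-dien-1-ol, 3,4,5-trimethoxybenzoyl chloride, 3,4-dimethoxybenzaldehyde, B2pin2 and (R)-TRIP are taken as commercial. The target is (2R,3R,4S) in the ring numbering above, that is 2,3-cis and 3,4-trans.

Step 1
Reactants: 1 buta-2,3-dien-1-ol
Product: 2 (buta-2,3-dien-1-yloxy)tri(propan-2-yl)silane
Conditions: TIPSCl, imidazole, CH2Cl2, 0 °C → rt
Reagents that add atoms: chlorotri(propan-2-yl)silane (TIPSCl), CC(C)[Si](Cl)(C(C)C)C(C)C
Why: Standard silylation of a primary alcohol; the triisopropylsilyl group is chosen because it should survive the chloroborane by-product of step 2 and resist oxygen-to-oxygen migration under the basic conditions of step 3.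

Step 2
Reactants: 2 (buta-2,3-dien-1-yloxy)tri(propan-2-yl)silane (1.5 equiv), 3 3,4,5-trimethoxybenzoyl chloride
Product: 4 (2E)-2-[(4,4,5,5-tetramethyl-1,3,2-dioxaborolan-2-yl)methyl]-4-{[tri(propan-2-yl)silyl]oxy}-1-(3,4,5-trimethoxyphenyl)but-2-en-1-one
Conditions: B2pin2 (1.0 equiv), PdCl2(MeCN)2 (5 mol%), toluene, 80 °C
Reagents that add atoms: bis(pinacolato)diboron (B2pin2), CC1(C)OB(OC1(C)C)B1OC(C)(C)C(C)(C)O1
Why: Palladium-catalysed three-component acylboration of an allene, in which the aroyl chloride adds oxidatively to zerovalent palladium, acylpalladation of the terminal C=C from the face remote from CH2OTIPS puts the aroyl group on the central carbon with CH2OTIPS trans to the carbonyl (E), and transmetalation with B2pin2 followed by reductive elimination at the unsubstituted terminus delivers the allylboronate.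

Step 3
Reactants: 4 (2E)-2-[(4,4,5,5-tetramethyl-1,3,2-dioxaborolan-2-yl)methyl]-4-{[tri(propan-2-yl)silyl]oxy}-1-(3,4,5-trimethoxyphenyl)but-2-en-1-one (1.2 equiv), 5 3,4-dimethoxybenzaldehyde
Product: 8 [(3S,4R,5R)-5-(3,4-dimethoxyphenyl)-4-{[tri(propan-2-yl)silyl]oxymethyl}oxolan-3-yl](3,4,5-trimethoxyphenyl)methanone, via borate ester 6 (not isolated), via potassium alkoxide 7 (not isolated)
Conditions: (R)-TRIP [(R)-3,3'-bis(2,4,6-triisopropylphenyl)-1,1'-binaphthyl-2,2'-diyl hydrogen phosphate] (10 mol%), 4 Å MS, toluene, 0 °C → rt; then KOt-Bu (1.2 equiv), t-BuOH, THF, 0 °C → rt; aq NH4Cl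
Reagents that add atoms: none
Why: Proposed new method: the chiral phosphoric acid should hydrogen-bond to a boronate oxygen of 4 and to the formyl C–H of 5, so that the allyl unit is delivered through a closed chair transition state to the Re face of the aldehyde with allylic transposition, which forms C2–C3, leaves boron on O1 (borate 6) and unveils the enone C5H2=C4–C(=O)Ar; tert-butoxide then releases alkoxide 7, whose O1 adds to the enone terminus C5 and closes the oxolane ring in the 5-endo-trig mode (oxa-Michael addition), and the enolate is protonated reversibly by tert-butanol. The closest known reaction types are the allylboration of aldehydes with 2-alkoxycarbonyl-allylboronates (where the alkoxide lactonises instead), the phosphoric-acid-catalysed enantioselective allyl- and crotylboration of aryl aldehydes with pinacol boronates, and the base-mediated 5-endo-trig cyclisation of homoallylic alkoxides onto internal vinyl sulfones; with a ketone in place of the ester, conjugate addition at C5 is the only productive outlet for O1, since addition to the carbonyl is reversible. C2 (R) is controlled by the catalyst; C3 (R) by the chair transition state, in which the aryl group of 5 is equatorial and the CH2OTIPS group, cis to CH2B in (E)-4, is axial, so that the syn adduct and hence the 2,3-cis ring should result; C4 (S) by thermodynamic protonation of the enolate, trans to both neighbours. The step needs γ-selective C–C bond formation, secured by the cyclic transition state, and ring closure by O1 alone, secured by the migration-resistant silyl ether on the other oxygen. The geometrically unfavourable 5-endo-trig closure is the main uncertainty; the high electrophilicity of the aryl vinyl ketone and the reversibility of the addition should drive it to the oxolane.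

Step 4
Reactants: 8 [(3S,4R,5R)-5-(3,4-dimethoxyphenyl)-4-{[tri(propan-2-yl)silyl]oxymethyl}oxolan-3-yl](3,4,5-trimethoxyphenyl)methanone
Product: 9 [(3S,4R,5R)-5-(3,4-dimethoxyphenyl)-4-(hydroxymethyl)oxolan-3-yl](3,4,5-trimethoxyphenyl)methanone
Conditions: HF·pyridine, pyridine, THF, 0 °C → rt
Reagents that add atoms: none
Why: Fluoride-mediated cleavage of the primary silyl ether under buffered, non-basic conditions, which should avoid retro-oxa-Michael opening of the β-alkoxy ketone and leave the three stereocentres untouched.

Compound list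
1 | buta-2,3-dien-1-ol | C=C=CCO | starting material
2 | (buta-2,3-dien-1-yloxy)tri(propan-2-yl)silane | C=C=CCO[Si](C(C)C)(C(C)C)C(C)C | intermediate
3 | 3,4,5-trimethoxybenzoyl chloride | COc1cc(C(=O)Cl)cc(OC)c1OC | starting material
4 | (2E)-2-[(4,4,5,5-tetramethyl-1,3,2-dioxaborolan-2-yl)methyl]-4-{[tri(propan-2-yl)silyl]oxy}-1-(3,4,5-trimethoxyphenyl)but-2-en-1-one | COc1cc(C(=O)/C(CB2OC(C)(C)C(C)(C)O2)=C/CO[Si](C(C)C)(C(C)C)C(C)C)cc(OC)c1OC | intermediate
5 | 3,4-dimethoxybenzaldehyde | COc1ccc(C=O)cc1OC | starting material
6 | 2-[(1R,2R)-1-(3,4-dimethoxyphenyl)-3-methylidene-4-oxo-2-{[tri(propan-2-yl)silyl]oxymethyl}-4-(3,4,5-trimethoxyphenyl)butoxy]-4,4,5,5-tetramethyl-1,3,2-dioxaborolane (borate ester) | COc1ccc([C@H](OB2OC(C)(C)C(C)(C)O2)[C@@H](CO[Si](C(C)C)(C(C)C)C(C)C)C(=C)C(=O)c3cc(OC)c(OC)c(OC)c3)cc1OC | intermediate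
7 | potassium (1R,2R)-1-(3,4-dimethoxyphenyl)-3-methylidene-4-oxo-2-{[tri(propan-2-yl)silyl]oxymethyl}-4-(3,4,5-trimethoxyphenyl)butan-1-olate | COc1ccc([C@H]([O-])[C@@H](CO[Si](C(C)C)(C(C)C)C(C)C)C(=C)C(=O)c2cc(OC)c(OC)c(OC)c2)cc1OC.[K+] | intermediate
8 | [(3S,4R,5R)-5-(3,4-dimethoxyphenyl)-4-{[tri(propan-2-yl)silyl]oxymethyl}oxolan-3-yl](3,4,5-trimethoxyphenyl)methanone | COc1ccc([C@@H]2OC[C@@H](C(=O)c3cc(OC)c(OC)c(OC)c3)[C@@H]2CO[Si](C(C)C)(C(C)C)C(C)C)cc1OC | intermediate
9 | [(3S,4R,5R)-5-(3,4-dimethoxyphenyl)-4-(hydroxymethyl)oxolan-3-yl](3,4,5-trimethoxyphenyl)methanone | COc1ccc([C@@H]2OC[C@@H](C(=O)c3cc(OC)c(OC)c(OC)c3)[C@@H]2CO)cc1OC | target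

Total step count: 4. Longest linear sequence: 4 steps (1 → 2 → 4 → 8 → 9).

Steps most likely to fail

1. Step 3 (proposed new method). The deactivated 2-aroyl-allylboronate may add too slowly or with poor facial selectivity under the chiral acid. The alkoxide may also fail to close in the 5-endo-trig mode, or silyl migration may let the other oxygen close the ring.

2. Step 2. Alkene geometry or regiochemistry may be poorly controlled in the acylpalladation, the allylpalladium intermediate may undergo β-silyloxy elimination, or the chloroborane by-product may cleave the silyl ether. The fallback sets out from acid chloride 3 and returns at 4. Stille coupling of 3 with tributyl(vinyl)stannane (PdCl2(PPh3)2 cat., toluene) should give 1-(3,4,5-trimethoxyphenyl)prop-2-en-1-one F1. A DABCO-catalysed Morita–Baylis–Hillman reaction with 2-{[tri(propan-2-yl)silyl]oxy}acetaldehyde should give the allylic alcohol F2, and Ac2O/pyridine its acetate F3. Pd2(dba)3-catalysed substitution with B2pin2 through an equilibrating π-allylpalladium intermediate should then give the thermodynamically preferred (E)-boronate 4.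

3. Step 4. Desilylation may be accompanied by retro-oxa-Michael opening and re-closure through the liberated primary hydroxyl (ring isomerisation), by epimerisation at C4, or by acid-promoted ionisation at the benzylic C2. The fallback sets out from 8 and returns at 9. NaBH4 reduction of the ketone should give the carbinol F4 (epimers at the new centre), which can no longer open by retro-oxa-Michael reaction. TBAF should then give the diol F5, and activated MnO2 in CH2Cl2 should oxidise only the benzylic secondary alcohol back to the ketone, giving 9.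

Further compounds
F1 | step 2 | 1-(3,4,5-trimethoxyphenyl)prop-2-en-1-one | COc1cc(C(=O)C=C)cc(OC)c1OC
F2 | step 2 | 3-hydroxy-2-methylidene-4-{[tri(propan-2-yl)silyl]oxy}-1-(3,4,5-trimethoxyphenyl)butan-1-one (racemic) | COc1cc(C(=O)C(=C)C(O)CO[Si](C(C)C)(C(C)C)C(C)C)cc(OC)c1OC
F3 | step 2 | 3-methylidene-4-oxo-1-{[tri(propan-2-yl)silyl]oxy}-4-(3,4,5-trimethoxyphenyl)butan-2-yl acetate (racemic) | COc1cc(C(=O)C(=C)C(OC(C)=O)CO[Si](C(C)C)(C(C)C)C(C)C)cc(OC)c1OC
F4 | step 4 | [(3S,4R,5R)-5-(3,4-dimethoxyphenyl)-4-{[tri(propan-2-yl)silyl]oxymethyl}oxolan-3-yl](3,4,5-trimethoxyphenyl)methanol (both carbinol epimers) | COc1ccc([C@@H]2OC[C@@H](C(O)c3cc(OC)c(OC)c(OC)c3)[C@@H]2CO[Si](C(C)C)(C(C)C)C(C)C)cc1OC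
F5 | step 4 | [(3S,4R,5R)-5-(3,4-dimethoxyphenyl)-4-(hydroxymethyl)oxolan-3-yl](3,4,5-trimethoxyphenyl)methanol (both carbinol epimers) | COc1ccc([C@@H]2OC[C@@H](C(O)c3cc(OC)c(OC)c(OC)c3)[C@@H]2CO)cc1OC
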